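## Retrosynthetic overview

1. Target ⇐ global hydrogenolysis of a nonadeca-O-benzyl precursor. The two gallates go on last, onto the only two free hydroxyls (C3 of the middle and bottom units), because the top unit carries a 3-O-benzyl ether from its own synthesis.
2. Both interflavan bonds ⇐ Lewis-acid C4-cation/C8 Friedel–Crafts couplings (4β→8): first the epicatechin-derived lower dimer, then the top unit as the C4 electrophile.
3. Top unit ⇐ aryne annulation of 3,5-bis(benzyloxy)benzyne with an acyclic syn-aldol (β-hydroxy aldehyde). O1–C8a and C4a–C4 form in one operation, closing ring C and creating the C4 hydroxyl that the next coupling ionizes.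
4. Enabling feature: ring A of the top unit is a phloroglucinol ring whose adjacent carbons C8a (bearing O1) and C4a (bearing C4) sit next to the C5 oxygen. This is the pattern of a 3-alkoxyaryne, whose flanking oxygen sends the O-nucleophile to C8a and leaves the carbanion on C4a; C4 is a benzylic carbinol carbon (aldehyde before, cation after).
5. Ring order: ring B arrives with the aldehyde, ring A is attached and ring C closed together in the key step, and the middle and bottom units come from (−)-epicatechin. C2/C3 of the top unit come from an Evans syn-aldol.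

Key step: step 8

Remarks on the chemistry:
- Flavan numbering is used throughout; "top", "middle" and "bottom" refer to the three flavan units of the target, which is epicatechin-(4β→8)-epicatechin 3-O-gallate-(4β→8)-epicatechin 3-O-gallate.
- Compound 22 is expected as a mixture of C4 epimers. Its SMILES leaves C4 open because both epimers give the same C4 cation in step 12.
- Step 12 is a dehydrative coupling: the C4 hydroxyl of 22 leaves as water, which molecular sieves take up.
- Nucleophiles used in excess in steps 11 and 12 are assumed to be recovered by chromatography.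

## Route

Step 1
Reactants: 1 3,5-bis(benzyloxy)phenol
Product: 2 3,5-bis(benzyloxy)phenyl N-isopropylcarbamate
Conditions: i-PrNCO, Et3N (cat.), CH2Cl2, rt
Reagents that add atoms: isopropyl isocyanate, CC(C)N=C=O
Why: Base-catalysed addition of the phenol to the isocyanate (carbamoylation) installs a removable directing group for the next step.

Step 2
Reactants: 2 3,5-bis(benzyloxy)phenyl N-isopropylcarbamate
Product: 6 3,5-bis(benzyloxy)-2-(trimethylsilyl)phenyl N-isopropylcarbamate, via N-silyl carbamate 3 (not isolated), via aryllithium 4 (not isolated), via bis-silyl carbamate 5 (not isolated)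
Conditions: TBSOTf, TMEDA, Et2O, 0 °C → rt; n-BuLi, TMEDA, −78 °C; TMSCl, −78 °C → rt; aq. NaHSO4
Reagents that add atoms: chlorotrimethylsilane, C[Si](C)(C)Cl
Why: Directed ortho-metalation: after in-flask N-silylation the carbamate directs n-BuLi to the ring position flanked by the carbamate and a benzyloxy group (two such positions, equivalent by symmetry), TMSCl traps the aryllithium and the N-silyl group falls off on acidic work-up.

Step 3
Reactants: 6 3,5-bis(benzyloxy)-2-(trimethylsilyl)phenyl N-isopropylcarbamate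
Product: 8 3,5-bis(benzyloxy)-2-(trimethylsilyl)phenyl trifluoromethanesulfonate, via silylphenol 7 (not isolated)
Conditions: DBU, Et2NH, MeCN, 40 °C; then PhNTf2, rt
Reagents that add atoms: N-phenylbis(trifluoromethanesulfonimide), O=S(=O)(N(c1ccccc1)S(=O)(=O)C(F)(F)F)C(F)(F)F
Why: Base-induced carbamate cleavage (elimination to the isocyanate, scavenged by Et2NH as the urea) unmasks the phenoxide, which is triflated in the same flask to give the o-silylaryl triflate aryne precursor.

Step 4
Reactants: 9 (S)-4-benzyloxazolidin-2-one, 10 benzyloxyacetyl chloride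
Product: 12 (S)-4-benzyl-3-(benzyloxyacetyl)oxazolidin-2-one, via lithium oxazolidinide 11 (not isolated)
Conditions: n-BuLi, THF, −78 °C; then 10, −78 → 0 °C
Reagents that add atoms: none
Why: N-Acylation of the lithiated oxazolidinone with the acid chloride is the standard entry to the glycolate imide.

Step 5
Reactants: 12 (S)-4-benzyl-3-(benzyloxyacetyl)oxazolidin-2-one, 13 3,4-bis(benzyloxy)benzaldehyde
Product: 16 (4S)-4-benzyl-3-[(2S,3R)-2-(benzyloxy)-3-[3,4-bis(benzyloxy)phenyl]-3-hydroxypropanoyl]oxazolidin-2-one, via boron enolate 14 (not isolated), via boron aldolate 15 (not isolated)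
Conditions: n-Bu2BOTf, i-Pr2NEt, CH2Cl2, −78 → 0 °C; then 13, −78 → 0 °C; pH 7 buffer, MeOH, H2O2, 0 °C
Reagents that add atoms: none
Why: Evans syn-aldol: the Z-boron enolate reacts through a Zimmerman–Traxler chair on the face away from the auxiliary benzyl group, setting the (2S,3R) syn pair that becomes C3 and C2 (2,3-cis, both R) of the top unit.

Step 6
Reactants: 16 syn-aldol imide
Product: 17 (2S,3R)-2-(benzyloxy)-3-[3,4-bis(benzyloxy)phenyl]-3-hydroxy-N-methoxy-N-methylpropanamide
Conditions: MeNH(OMe)·HCl, AlMe3, CH2Cl2, −10 → 0 °C; aq. potassium sodium tartrate (KNaC4H4O6)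
Reagents that add atoms: N,O-dimethylhydroxylamine hydrochloride, CNOC.Cl
Why: Weinreb transamidation by the aluminium amide, assisted by the free β-hydroxyl, cleaves the auxiliary without touching either stereocentre.

Step 7
Reactants: 17 Weinreb amide
Product: 19 (2S,3R)-2-(benzyloxy)-3-[3,4-bis(benzyloxy)phenyl]-3-hydroxypropanal, via aluminium hemiaminal 18 (not isolated)
Conditions: i-Bu2AlH (2.5 equiv), THF, −78 °C; aq. potassium sodium tartrate (KNaC4H4O6), 0 °C; used crude at once
Reagents that add atoms: none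
Why: Hydride reduction of a Weinreb amide stops at the chelated tetrahedral intermediate, which releases the aldehyde only on work-up, so over-reduction is avoided.

Step 8
Reactants: 19 (2S,3R)-2-(benzyloxy)-3-[3,4-bis(benzyloxy)phenyl]-3-hydroxypropanal, 8 3,5-bis(benzyloxy)-2-(trimethylsilyl)phenyl trifluoromethanesulfonate
Product: 22 (2R,3R)-3,5,7-tris(benzyloxy)-2-[3,4-bis(benzyloxy)phenyl]chroman-4-ol (C4 epimers), via aryne 20 (not isolated), via aryl anion 21 (not isolated)
Conditions: KF, 18-crown-6, THF, −20 → 0 °C, slow addition of 8 (1.2 equiv)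
Reagents that add atoms: none
Why: Proposed new method: fluoride-induced 1,2-elimination of 8 releases aryne 20, the fluoride-hydrogen-bonded benzylic hydroxyl of 19 adds to the aryne carbon remote from the flanking benzyloxy group, and the resulting aryl anion 21 (ortho to the new ether oxygen, next to the C5 oxygen) adds to the tethered aldehyde before it is protonated, so that O1–C8a and C4a–C4 form in one operation and the former hydroxyl proton ends on the C4 oxygen. The closest known reaction types are the aryne annulation of salicylaldehydes and salicylates (O-arylation followed by intramolecular carbonyl addition to xanthydrols and xanthones) and three-component couplings of arynes with a heteroatom nucleophile and an aldehyde; what is new is an aliphatic aldol (β-hydroxy aldehyde) as the tethered O-nucleophile/C-electrophile pair. Ring C closes by 6-exo-trig attack of the aryl carbanion on the C=O group. C2 and C3 are carried over from 19 unchanged because no bond to either centre is made or broken; the new carbinol centre C4 needs no control (a half-chair with the C2 aryl group pseudo-equatorial should favour the 3,4-trans alcohol) since C4 is ionized in step 12. The step needs regioselectivity on the aryne, secured by the inductive polarization of the triple bond by the adjacent benzyloxy group (attack meta to it, as for 3-alkoxyarynes); chemoselective O-arylation, secured by 19 holding a single free hydroxyl; and ring closure faster than proton quench or retro-aldol cleavage, secured by a reactive aldehyde in a six-membered transition state, the low temperature and the absence of a stoichiometric strong base.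

Step 9
Reactants: 23 (−)-epicatechin
Product: 24 5,7,3',4'-tetra-O-benzyl-(−)-epicatechin
Conditions: BnBr, K2CO3, DMF, 0 °C → rt
Reagents that add atoms: benzyl bromide, BrCc1ccccc1
Why: Williamson etherification with a carbonate base alkylates the four phenols and leaves the far less acidic C3 alcohol free.

Step 10
Reactants: 24 5,7,3',4'-tetra-O-benzyl-(−)-epicatechin
Product: 25 (2R,3R,4S)-5,7-bis(benzyloxy)-2-[3,4-bis(benzyloxy)phenyl]-4-(2-ethoxyethoxy)chroman-3-ol
Conditions: DDQ, 2-ethoxyethanol, CH2Cl2, rt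
Reagents that add atoms: 2-ethoxyethanol, CCOCCO
Why: DDQ benzylic oxidation: hydride abstraction at C4 gives the ring-A-stabilized cation, which the alcohol traps anti to the C3 hydroxyl (4β); this centre is ionized again in step 11.

Step 11
Reactants: 25 4β-(2-ethoxyethoxy) electrophile, 24 5,7,3',4'-tetra-O-benzyl-(−)-epicatechin (4 equiv)
Product: 26 5,7,3',4'-tetra-O-benzylepicatechin-(4β→8)-5,7,3',4'-tetra-O-benzylepicatechin (octa-O-benzyl procyanidin B2)
Conditions: TMSOTf (cat.), CH2Cl2, −78 °C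
Reagents that add atoms: none
Why: Lewis-acid Friedel–Crafts-type flavan coupling: the C4 cation is attacked by C8 (the most nucleophilic ring-A position) of excess 24 from the β-face, anti to the C3 oxygen and the cis C2 aryl group, setting the 3,4-trans (4β) centre of the future middle unit.

Step 12
Reactants: 22 top-unit chroman-4-ol, 26 octa-O-benzyl procyanidin B2 (2.5 equiv)
Product: 27 3,5,7,3',4'-penta-O-benzylepicatechin-(4β→8)-5,7,3',4'-tetra-O-benzylepicatechin-(4β→8)-5,7,3',4'-tetra-O-benzylepicatechin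
Conditions: TMSOTf (0.2 equiv), 4 Å molecular sieves, CH2Cl2, −78 → −40 °C
Reagents that add atoms: none
Why: Dehydrative Friedel–Crafts-type flavan coupling: the acid ionizes the benzylic C4 hydroxyl of either epimer of 22 (lost as water, taken up by the sieves) to the ring-A-stabilized C4 cation, which C8 of the upper unit of 26 attacks on the β-face, anti to the C3 benzyloxy group, setting the top-unit C4 as the 3,4-trans (4β→8) centre.

Step 13
Reactants: 27 trimer diol, 28 3,4,5-tris(benzyloxy)benzoic acid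
Product: 30 27 bearing 3,4,5-tris(benzyloxy)benzoyl esters on the C3 oxygens of the middle and bottom units, via O-acylisourea 29 (not isolated)
Conditions: 28 (6 equiv), DCC, DMAP, CH2Cl2, rt → 40 °C
Reagents that add atoms: none
Why: Steglich esterification acylates the only two free hydroxyls; the top unit is excluded by its 3-O-benzyl ether.

Step 14
Reactants: 30 nonadeca-O-benzyl precursor
Product: 31 epicatechin-(4β→8)-epicatechin 3-O-gallate-(4β→8)-epicatechin 3-O-gallate (target)
Conditions: H2 (1 atm), Pd(OH)2/C, THF/MeOH/H2O, rt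
Reagents that add atoms: none
Why: Hydrogenolysis should remove all nineteen benzyl ethers (eighteen phenolic, one aliphatic) while leaving the gallate esters, the interflavan bonds and every stereocentre untouched.

## Compound list

1 | 3,5-bis(benzyloxy)phenol | Oc1cc(OCc2ccccc2)cc(OCc2ccccc2)c1 | starting material
2 | 3,5-bis(benzyloxy)phenyl N-isopropylcarbamate | CC(C)NC(=O)Oc1cc(OCc2ccccc2)cc(OCc2ccccc2)c1 | intermediate
3 | N-(tert-butyldimethylsilyl) derivative of 2 | CC(C)N([Si](C)(C)C(C)(C)C)C(=O)Oc1cc(OCc2ccccc2)cc(OCc2ccccc2)c1 | intermediate (not isolated)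
4 | 2-lithio derivative of 3 | CC(C)N([Si](C)(C)C(C)(C)C)C(=O)Oc1cc(OCc2ccccc2)cc(OCc2ccccc2)c1[Li] | intermediate (not isolated)
5 | N-(tert-butyldimethylsilyl)-2-(trimethylsilyl) carbamate | CC(C)N([Si](C)(C)C(C)(C)C)C(=O)Oc1cc(OCc2ccccc2)cc(OCc2ccccc2)c1[Si](C)(C)C | intermediate (not isolated)
6 | 3,5-bis(benzyloxy)-2-(trimethylsilyl)phenyl N-isopropylcarbamate | CC(C)NC(=O)Oc1cc(OCc2ccccc2)cc(OCc2ccccc2)c1[Si](C)(C)C | intermediate
7 | 3,5-bis(benzyloxy)-2-(trimethylsilyl)phenol (as its DBU salt) | Oc1cc(OCc2ccccc2)cc(OCc2ccccc2)c1[Si](C)(C)C | intermediate (not isolated)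
8 | 3,5-bis(benzyloxy)-2-(trimethylsilyl)phenyl trifluoromethanesulfonate | C[Si](C)(C)c1c(OS(=O)(=O)C(F)(F)F)cc(OCc2ccccc2)cc1OCc1ccccc1 | intermediate
9 | (S)-4-benzyloxazolidin-2-one | O=C1N[C@@H](Cc2ccccc2)CO1 | starting material
10 | benzyloxyacetyl chloride | O=C(Cl)COCc1ccccc1 | starting material
11 | lithium salt of 9 | [Li+].O=C1[N-][C@@H](Cc2ccccc2)CO1 | intermediate (not isolated)
12 | (S)-4-benzyl-3-(benzyloxyacetyl)oxazolidin-2-one | O=C(COCc1ccccc1)N1C(=O)OC[C@@H]1Cc1ccccc1 | intermediate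
13 | 3,4-bis(benzyloxy)benzaldehyde | O=Cc1ccc(OCc2ccccc2)c(OCc2ccccc2)c1 | starting material
14 | Z-dibutylboron enolate of 12 | CCCCB(CCCC)O/C(=C\OCc1ccccc1)N1C(=O)OC[C@@H]1Cc1ccccc1 | intermediate (not isolated)
15 | dibutylboron aldolate of 16 | O=C([C@@H](OCc1ccccc1)[C@H](OB(CCCC)CCCC)c1ccc(OCc2ccccc2)c(OCc2ccccc2)c1)N1C(=O)OC[C@@H]1Cc1ccccc1 | intermediate (not isolated)
16 | (4S)-4-benzyl-3-[(2S,3R)-2-(benzyloxy)-3-[3,4-bis(benzyloxy)phenyl]-3-hydroxypropanoyl]oxazolidin-2-one | O=C([C@@H](OCc1ccccc1)[C@H](O)c1ccc(OCc2ccccc2)c(OCc2ccccc2)c1)N1C(=O)OC[C@@H]1Cc1ccccc1 | intermediate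
17 | (2S,3R)-2-(benzyloxy)-3-[3,4-bis(benzyloxy)phenyl]-3-hydroxy-N-methoxy-N-methylpropanamide | CON(C)C(=O)[C@@H](OCc1ccccc1)[C@H](O)c1ccc(OCc2ccccc2)c(OCc2ccccc2)c1 | intermediate
18 | bis(diisobutylaluminium) hemiaminal/alkoxide of 17 | CON(C)C(O[Al](CC(C)C)CC(C)C)[C@@H](OCc1ccccc1)[C@H](O[Al](CC(C)C)CC(C)C)c1ccc(OCc2ccccc2)c(OCc2ccccc2)c1 | intermediate (not isolated)
19 | (2S,3R)-2-(benzyloxy)-3-[3,4-bis(benzyloxy)phenyl]-3-hydroxypropanal | O=C[C@@H](OCc1ccccc1)[C@H](O)c1ccc(OCc2ccccc2)c(OCc2ccccc2)c1 | intermediate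
20 | 3,5-bis(benzyloxy)benzyne | C1#CC(OCc2ccccc2)=CC(OCc2ccccc2)=C1 | intermediate (not isolated)
21 | potassium 2-aryloxy-4,6-bis(benzyloxy)phenyl anion (O-arylated 19) | [K+].O=C[C@@H](OCc1ccccc1)[C@H](Oc1cc(OCc2ccccc2)cc(OCc2ccccc2)[c-]1)c1ccc(OCc2ccccc2)c(OCc2ccccc2)c1 | intermediate (not isolated)
22 | (2R,3R)-3,5,7-tris(benzyloxy)-2-[3,4-bis(benzyloxy)phenyl]chroman-4-ol (C4 epimers) | OC1c2c(OCc3ccccc3)cc(OCc3ccccc3)cc2O[C@H](c2ccc(OCc3ccccc3)c(OCc3ccccc3)c2)[C@@H]1OCc1ccccc1 | intermediate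
23 | (−)-epicatechin, (2R,3R) | O[C@@H]1Cc2c(O)cc(O)cc2O[C@@H]1c1ccc(O)c(O)c1 | starting material
24 | 5,7,3',4'-tetra-O-benzyl-(−)-epicatechin | O[C@@H]1Cc2c(OCc3ccccc3)cc(OCc3ccccc3)cc2O[C@@H]1c1ccc(OCc2ccccc2)c(OCc2ccccc2)c1 | intermediate
25 | (2R,3R,4S)-5,7-bis(benzyloxy)-2-[3,4-bis(benzyloxy)phenyl]-4-(2-ethoxyethoxy)chroman-3-ol | O[C@@H]1[C@@H](OCCOCC)c2c(OCc3ccccc3)cc(OCc3ccccc3)cc2O[C@@H]1c1ccc(OCc2ccccc2)c(OCc2ccccc2)c1 | intermediate
26 | octa-O-benzyl procyanidin B2 (4β→8 dimer, two free C3 hydroxyls) | O[C@@H]1[C@@H](c2c(OCc3ccccc3)cc(OCc3ccccc3)c3c2O[C@H](c2ccc(OCc4ccccc4)c(OCc4ccccc4)c2)[C@H](O)C3)c2c(OCc3ccccc3)cc(OCc3ccccc3)cc2O[C@@H]1c1ccc(OCc2ccccc2)c(OCc2ccccc2)c1 | intermediate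
27 | trideca-O-benzyl trimer (top unit 3-O-benzyl; free C3 hydroxyls on middle and bottom units) | O[C@@H]1[C@@H](c2c(OCc3ccccc3)cc(OCc3ccccc3)c3c2O[C@H](c2ccc(OCc4ccccc4)c(OCc4ccccc4)c2)[C@H](O)C3)c2c(OCc3ccccc3)cc(OCc3ccccc3)c([C@H]3c4c(OCc5ccccc5)cc(OCc5ccccc5)cc4O[C@H](c4ccc(OCc5ccccc5)c(OCc5ccccc5)c4)[C@@H]3OCc3ccccc3)c2O[C@@H]1c1ccc(OCc2ccccc2)c(OCc2ccccc2)c1 | intermediate
28 | 3,4,5-tris(benzyloxy)benzoic acid | O=C(O)c1cc(OCc2ccccc2)c(OCc2ccccc2)c(OCc2ccccc2)c1 | starting material
29 | O-acylisourea of 28 with DCC | O=C(OC(=NC1CCCCC1)NC1CCCCC1)c1cc(OCc2ccccc2)c(OCc2ccccc2)c(OCc2ccccc2)c1 | intermediate (not isolated)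
30 | nonadeca-O-benzyl precursor (27 with tri-O-benzylgalloyl esters on middle and bottom C3 oxygens) | O=C(O[C@@H]1[C@@H](c2c(OCc3ccccc3)cc(OCc3ccccc3)c3c2O[C@H](c2ccc(OCc4ccccc4)c(OCc4ccccc4)c2)[C@H](OC(=O)c2cc(OCc4ccccc4)c(OCc4ccccc4)c(OCc4ccccc4)c2)C3)c2c(OCc3ccccc3)cc(OCc3ccccc3)c([C@H]3c4c(OCc5ccccc5)cc(OCc5ccccc5)cc4O[C@H](c4ccc(OCc5ccccc5)c(OCc5ccccc5)c4)[C@@H]3OCc3ccccc3)c2O[C@@H]1c1ccc(OCc2ccccc2)c(OCc2ccccc2)c1)c1cc(OCc2ccccc2)c(OCc2ccccc2)c(OCc2ccccc2)c1 | intermediate
31 | epicatechin-(4β→8)-epicatechin 3-O-gallate-(4β→8)-epicatechin 3-O-gallate; top (2R,3R,4R), middle (2R,3R,4S), bottom (2R,3R) | O=C(O[C@@H]1[C@@H](c2c(O)cc(O)c3c2O[C@H](c2ccc(O)c(O)c2)[C@H](OC(=O)c2cc(O)c(O)c(O)c2)C3)c2c(O)cc(O)c([C@H]3c4c(O)cc(O)cc4O[C@H](c4ccc(O)c(O)c4)[C@@H]3O)c2O[C@@H]1c1ccc(O)c(O)c1)c1cc(O)c(O)c(O)c1 | target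

## Step count and risks

Total step count: 14. Longest linear sequence: 8 steps (steps 4, 5, 6, 7, 8, 12, 13, 14). The aryne precursor (steps 1–3) and the lower dimer (steps 9–11) are convergent branches.

Steps most likely to fail:

1. Step 8 (Proposed new method). The aryl anion may be protonated before it closes the ring, giving plain O–H insertion. Fluoride may also trigger retro-aldol cleavage or C3 epimerization of the hydroxy aldehyde, and the product alcohol may be arylated a second time. Fallback by known chemistry, building the top-unit electrophile from the natural flavan instead of by annulation: it sets out from 25, which is 3-O-benzylated (NaH, BnBr, n-Bu4NI cat., DMF, 0 °C → rt) to (2R,3R,4S)-3,5,7-tris(benzyloxy)-2-[3,4-bis(benzyloxy)phenyl]-4-(2-ethoxyethoxy)chromane F1. F1 replaces 22 in the TMSOTf coupling with 26 (TMSOTf, CH2Cl2, −78 → −40 °C, loss of 2-ethoxyethanol) and the route is rejoined at 27.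

2. Step 12. The product's own top-unit ring A may react with further cation (chain growth), attack may occur through C6, the acid may exchange the existing interflavan bond, or the water set free may slow the ionization. Fallback with a blocking group, so that one equivalent of dimer suffices: it sets out from 22, which is brominated at C8 (N-bromosuccinimide, CH2Cl2, −40 → 0 °C) to the 8-bromo chroman-4-ol F2. Dehydrative coupling of F2 with one equivalent of 26 (TMSOTf, 4 Å molecular sieves, CH2Cl2, −78 °C) should give the 8-bromo trimer diol F3, whose capped top unit cannot grow further. Digalloylation as in step 13 gives the 8-bromo nonadeca-O-benzyl precursor F4. Hydrogenolysis (H2, Pd(OH)2/C, Et3N, THF/MeOH/H2O) removes bromine together with the benzyl groups and rejoins the route at 31.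

3. Step 7. The α-alkoxy-β-hydroxy aldehyde may epimerize at the α-carbon, undergo retro-aldol cleavage or self-condense during reduction and work-up. Fallback that avoids the amide reduction: it sets out from 16, whose auxiliary is removed reductively (LiBH4, MeOH 1 equiv, Et2O, 0 °C) to (1R,2R)-2-(benzyloxy)-1-[3,4-bis(benzyloxy)phenyl]propane-1,3-diol F5. Chemoselective oxidation of the primary alcohol (TEMPO cat., PhI(OAc)2, CH2Cl2, rt) rejoins the route at 19, which is then used at once in step 8.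

Further compounds
F1 | step 8 | (2R,3R,4S)-3,5,7-tris(benzyloxy)-2-[3,4-bis(benzyloxy)phenyl]-4-(2-ethoxyethoxy)chromane | C(O[C@@H]1[C@@H](OCCOCC)c2c(OCc3ccccc3)cc(OCc3ccccc3)cc2O[C@@H]1c1ccc(OCc2ccccc2)c(OCc2ccccc2)c1)c1ccccc1
F2 | step 12 | (2R,3R)-3,5,7-tris(benzyloxy)-2-[3,4-bis(benzyloxy)phenyl]-8-bromochroman-4-ol (C4 epimers) | OC1c2c(OCc3ccccc3)cc(OCc3ccccc3)c(Br)c2O[C@H](c2ccc(OCc3ccccc3)c(OCc3ccccc3)c2)[C@@H]1OCc1ccccc1
F3 | step 12 | 8-bromo derivative (top unit) of trimer diol 27 | O[C@@H]1[C@@H](c2c(OCc3ccccc3)cc(OCc3ccccc3)c3c2O[C@H](c2ccc(OCc4ccccc4)c(OCc4ccccc4)c2)[C@H](O)C3)c2c(OCc3ccccc3)cc(OCc3ccccc3)c([C@H]3c4c(OCc5ccccc5)cc(OCc5ccccc5)c(Br)c4O[C@H](c4ccc(OCc5ccccc5)c(OCc5ccccc5)c4)[C@@H]3OCc3ccccc3)c2O[C@@H]1c1ccc(OCc2ccccc2)c(OCc2ccccc2)c1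
F4 | step 12 | 8-bromo derivative (top unit) of precursor 30 | O=C(O[C@@H]1[C@@H](c2c(OCc3ccccc3)cc(OCc3ccccc3)c3c2O[C@H](c2ccc(OCc4ccccc4)c(OCc4ccccc4)c2)[C@H](OC(=O)c2cc(OCc4ccccc4)c(OCc4ccccc4)c(OCc4ccccc4)c2)C3)c2c(OCc3ccccc3)cc(OCc3ccccc3)c([C@H]3c4c(OCc5ccccc5)cc(OCc5ccccc5)c(Br)c4O[C@H](c4ccc(OCc5ccccc5)c(OCc5ccccc5)c4)[C@@H]3OCc3ccccc3)c2O[C@@H]1c1ccc(OCc2ccccc2)c(OCc2ccccc2)c1)c1cc(OCc2ccccc2)c(OCc2ccccc2)c(OCc2ccccc2)c1
F5 | step 7 | (1R,2R)-2-(benzyloxy)-1-[3,4-bis(benzyloxy)phenyl]propane-1,3-diol | OC[C@@H](OCc1ccccc1)[C@H](O)c1ccc(OCc2ccccc2)c(OCc2ccccc2)c1
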